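All runs are calculated from invented constants; scatter was added.

At 30.0 h the ash flask read 56.8% left-handed product, and I stopped at that reading, since it stands above 50.0%, the left-handed substrate's share of the charge.

| setting | ash | oak | flask |
|---|---|---|---|
| left-handed substrate | 0.18 M | 0.12 M | 0.18 M |
| right-handed substrate | 0.18 M | 0.12 M | 0.18 M |
| coupling partner | 2.2 equiv | 2.2 equiv | 2.20 equiv |
| racemization catalyst | 0.5 mol% | 0.5 mol% | 0.5 mol% |
| added ligand | 1.6 mM | 1.6 mM | 1.6 mM |
| remark | the very flask that is asked about, followed so far | run made earlier |  |
| time |  |  | 4.0 d |

ash run (percent of the left-handed substrate and right-handed substrate together charged)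

| time / h | left-handed product / % | right-handed product / % |
|---|---|---|
| 2.50 | 29.9 | 1.7 |
| 5.00 | 38.0 | 1.9 |
| 12.0 | 51.4 | 2.8 |
| 30.0 | 56.8 | 5.0 |

oak run (percent of the left-handed substrate and right-handed substrate together charged)

| time / d | left-handed product / % | right-handed product / % |
|---|---|---|
| 0.333 | 39.4 | 0.1 |
| 1.04 | 53.3 | 3.4 |
| 1.67 | 55.1 | 5.7 |
| 3.00 | 59.8 | 6.9 |

(standard deviation of a reading: 1 percentage point)

- coupling partner is single-handed; left-handed substrate and right-handed substrate are mirror images of each other, charged as a racemate, each of them at the stated concentration
- an excess is below zero if the other one leads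
- the handed part of coupling partner does not stay in what it makes, so the products of the two hands are mirror images too

1. left-handed product and right-handed product together, in percent of the left-handed substrate and right-handed substrate charged together, at 4.0 d
2. excess of left-handed product over right-handed product in the product at 4.0 d
3. whether the exchange between left-handed substrate and right-handed substrate keeps pace with the reaction: how far the product's excess at 4.0 d gets from its value without exchange to its value with instant exchange (above 80% keeps pace, below 20% hardly takes part, else lags behind)

With the main step alone, coupling partner and left-handed substrate, left-handed product stops at 50.0% and the excess is complete. The slower coupling of right-handed substrate adds right-handed product: at 5.00 h ash read 1.9% against 38.0%, an excess of 90.5%. Exchange then carries left-handed product past 50.0%.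

Both couplings need coupling partner, so I took its charged concentration as the pace. My clock factor, f, is the ratio of that concentration in two flasks of equal equivalents and catalyst loading: 1.50 for ash over oak. An oak time divided by f should read on ash. Oak's 0.333 d becomes 5.33 h, and oak's 39.4% lies near ash's 38.0% at 5.00 h. So oak's last reading stands for ash at 2.00 d.

Left-handed product gained 5.4 percentage points in the 18.0 h before 30.0 h, then 3 points in the next 18.0 h, a ratio of 0.556. Right-handed product gained 2.2 points, then 1.9 points. I continued for 2.67 more such spans, shrinking the left gain by that ratio and holding the right gain. That gave 62.8% and 12.0%, so y of 74.7% and an excess of 68.0%. Without exchange, left-handed product capped at 50.0% gives 61.4%. Taking 90.5% for instant exchange, I got 22.7% of the way. That stands above the 20% mark. It stands below the 80% mark, so I called the exchange lagging behind.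

The forecast said 75%, 75% and lags behind, on the ground “Roughly 30 % of the new product is right-handed”, and its excess stands above mine.

The flask gave y of 72.9% and an excess of 69.8%; the exchange lags behind, at 37% of the way.

    racemization catalyst + added ligand ⇌ idle complex (K = 1430 L mol⁻¹, k = 170 L mol⁻¹ min⁻¹)
    coupling partner → decomposition product (k = 3.21 × 10⁻⁶ min⁻¹)
    left-handed substrate + racemization catalyst ⇌ right-handed substrate + racemization catalyst, rate k3*[racemization catalyst]*[left-handed substrate] forward; the back reaction follows from the equilibrium constant (k = 3.31 L mol⁻¹ min⁻¹)
    coupling partner + left-handed substrate → left-handed product (k = 0.0168 L mol⁻¹ min⁻¹)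
    coupling partner + right-handed substrate → right-handed product (k = 3.21 × 10⁻⁴ L mol⁻¹ min⁻¹)
    2 racemization catalyst → spent catalyst (k = 47.8 L mol⁻¹ min⁻¹)

By the clock, oak's 3.00 d stood for this flask at 2.00 d, where the flask held 59.4% and 7.12% against oak's 59.8% and 6.9%. The neighbour flask, with 0.880 equiv of coupling partner, breaks the equal equivalents that f asks for, so I read no clock time for it. Its charge allowed 0.440 mol per mol of both substrates, so coupling partner was the limiting reagent there. At 4.00 d that neighbour flask held 0.159% of its coupling partner, with y of 43.8% and an excess of 93.5%.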